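8.00 h was the number I started from: that is how long noon and midnight stand at 80 °C before the end. I wanted one clock that would turn those hours into a share, meaning first product divided by first product plus bis adduct.

| flask | substrate | reagent | temperature | remark | time |
|---|---|---|---|---|---|
| elm | 33 mM | 1.8 equiv | 65 °C | run made earlier |  |
| oak | 33 mM | 0.90 equiv | 80 °C | run made earlier |  |
| maple | 33 mM | 3.6 equiv | 65 °C | run made earlier |  |
| noon | 33 mM | 1.80 equiv |  | everything together at the start at 50 °C, warmed to 80 °C at 12 h | 20 h |
| spring | 33 mM | 1.80 equiv (fed, over 12 h) | 80 °C | all else is in the flask from the start; the feed brings no volume worth counting | 20 h |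
| autumn | 33 mM | 1.80 equiv (fed, over 80 min) | 80 °C | all else is in the flask from the start; the feed brings no volume worth counting | 20 h |
| midnight | 33 mM (fed, over 12 h) | 1.80 equiv |  | the addition at 50 °C, then warmed to 80 °C; the feed brings no volume worth counting | 20 h |
| summer | 33 mM (fed, over 12 h) | 1.80 equiv | 80 °C | all else is in the flask from the start; the feed brings no volume worth counting | 20 h |

- elm (time / h: first product / %, bis adduct / %): 2.00: 5, 1; 3.00: 7, 0; 4.00: 9, 0; 6.00: 13, 4; 10.0: 14, 9; 15.0: 15, 13; 25.0: 16, 17
- oak (time / h: first product / %, bis adduct / %): 1.50: 4, 0; 2.50: 6, 0; 4.00: 9, 2; 6.00: 7, 4; 8.00: 8, 4; 12.0: 6, 6; 20.0: 2, 12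
- maple (time / h: first product / %, bis adduct / %): 6.00: 18, 9; 12.0: 16, 26; 15.0: 13, 32; 25.0: 11, 47; 30.0: 8, 56; 40.0: 3, 65

(readings scatter by 1.5 percentage points)

1. which flask leads in share of first product in first product plus bis adduct ("all alike" within 1.5 percentage points) (noon / spring / autumn / midnight / summer / all alike)
2. share of first product in first product plus bis adduct at the end, noon
3. share of first product in first product plus bis adduct at the end, spring
4. share of first product in first product plus bis adduct at the end, autumn
5. share of first product in first product plus bis adduct at the end, midnight
6. share of first product in first product plus bis adduct at the end, summer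



I assumed that first product forms and is lost in steps that both go with reagent. Dividing one rate by the other then removes reagent and time and ties the share to how far the substrate has gone, through a ratio of constants, a selectivity factor. So at one temperature and one substrate charge, the share should follow the product of equivalents and hours. For noon and midnight I counted the cold hours as zero, which gave 16.0 h on the oak clock, the hours oak needs at 80 °C to reach the same product.

The first way read oak directly. Its shares were 50.0% at 12.0 h and 14.3% at 20.0 h, and a straight line between them gave 32.1%.

The second way went through 65 °C. Elm at 25.0 h read 48.5%, close to oak at 12.0 h, so by these two scattered readings one unit of that product at 80 °C counted as 4.17 units at 65 °C. That put noon and midnight at 16.7 h on maple, and a line between maple's shares at 15.0 h and 25.0 h gave 27.2%.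

The two readings parted by 4.9 percentage points, while one standard deviation more first product in oak's reading at 20.0 h lifts the first way by 4.1 points, so I could only suspect a cause. The clock counts charged reagent, yet reagent is consumed. Oak, charged with 0.90 equiv, has less than these flasks, so for the same uptake it loses a greater fraction, and I took its clock to flatter the share. Maple, charged with 3.6 equiv, has more, and I took it to err the other way, though it differs from oak in temperature as well. I therefore committed to the middle, 29.7%, for both noon and midnight. Spring, autumn and summer stand at 80 °C throughout, and with spring's feed counted at half strength its clock reaches 28.0 h, longer than the 16.0 h of noon and midnight, so I expected the lead from noon or midnight.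

The forecast said midnight, with noon 37%, spring 19%, autumn 4%, midnight 40% and summer 8%, on the ground that “Noon and midnight keep only 8 h at 80 °C”. My share stood below its noon figure.

The flask that led was midnight, at 31.8%. Noon gave 29.8%, spring 18.6%, autumn 10.2% and summer 17.3%, so my figure for the clock of 16.0 h lay 2.1 points under midnight.

    reagent + other mono adduct → bis adduct (k = 1.90 × 10⁻⁴ /M/s, Ea = 64.0 kJ/mol)
    substrate + reagent ⇌ first product (K = 11.0 /M, k = 4.50 × 10⁻⁴ /M/s, Ea = 65.0 kJ/mol, ΔH = −42.0 kJ/mol)
    first product → over-reaction product (k = 4.30 × 10⁻⁹ /s, Ea = 129 kJ/mol)
    substrate + reagent → other mono adduct (k = 5.90 × 10⁻⁴ /M/s, Ea = 90.0 kJ/mol)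
    reagent + first product → bis adduct (k = 0.00110 /M/s, Ea = 88.0 kJ/mol)
    (constants at 80 °C)

The neighbour of midnight charged with 8.2 mM of substrate, equivalents held, has its reagent diluted in step with the charge, which shrinks the clock in proportion, to 3.98 h. Oak at 4.00 h read a share of 81.8%, and one standard deviation more bis adduct in that reading makes it 72.0%. The neighbour ended at 69.5%.

(The earlier runs and the new flask were computed for substances that don't exist, and the scatter is random.)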